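## The problem

Compound 41 is a stilbenoid trimer built around one benzene ring (ring A). Going round ring A, the six carbons carry in turn the oxygen of dihydrofuran 1, a hydrogen, the oxygen of dihydrofuran 2, C-3′ of furan 2, a CH2 group and C-3 of furan 1. The CH2 and C-3 are bridged through a CH(2,4-dihydroxyphenyl) carbon and a 3,5-dioxygenated benzene (ring B) into a seven-membered carbocycle, so two 2,3-diaryl-2,3-dihydrobenzofurans sit on a dibenzocycloheptane. Five stereocentres must be set: the CH(aryl) carbon of the seven-membered ring (R), C-2/C-3 of furan 1 (R,R) and C-2′/C-3′ of furan 2 (S,S); both furans are 2,3-trans but of opposite local handedness. The CH(aryl) centre is 1,4 to C-3 across the seven-membered ring and remote from furan 2, so relay from centre to centre cannot be relied on. Each O-benzylic C-2, however, can be equilibrated by reversible C–O ionisation and will follow its C-3 neighbour to trans, so three centres need reagent control and two can be left to thermodynamics. Nine phenols, two benzylic aryl ethers and five electron-rich arenes exclude strong oxidants and unselective electrophiles, and every acidic step becomes a question of which benzylic C–O bond ionises; the phenols travel as methyl ethers and are freed last. The feature that invites a late construction of ring A is its pattern: a resorcinol whose only C–H lies between the two oxygens and whose other three positions carry contiguous carbon substituents, two of them ring atoms of the seven-membered ring. That is the pattern formed when the C=C bond of a cycloheptenyl ketene and a two-carbon ynol ether are merged into a benzene ring.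

## Retrosynthesis

**Phenols.** 41 is taken back to its nonamethyl ether 40, so one Lewis-acid operation ends the route. Methyl is preferred to benzyl because benzylic ethers serve as C–H insertion sites at two points and because hydrogenolysis would endanger the dihydrofuran C–O bonds. The forward step must cleave nine aryl methyl ethers without opening the furans irreversibly.

**C-2 and C-2′.** 40 is derived from its bis-cis isomer 39. No bond of the skeleton is cut; the two O-benzylic centres are allowed to equilibrate under acid. This frees both ring closures from having to deliver trans geometry: only C-3 and C-3′ must be right.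

**Furan 2.** The C-3′–C-2′ bond of 39 is cut. Forward, a diaryl carbene at C-3′ (from hydrazone 37 through diazo compound 38) inserts into an O–CH2 bond of a 2,4-dimethoxybenzyl ether. The neighbouring cut at O–C-2′ (a quinone methide annulation) is shorter, but it would leave C-3′ to the influence of distant centres; the carbene route puts it under a chiral dirhodium catalyst. Ketone 36 comes from aldehyde 31 by etherification with alcohol 32 (33), addition of Grignard reagent 34 (35) and oxidation. The precursor 31 lacks one ring, two stereocentres and both outer aryl groups of furan 2.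

**Formyl group and free phenol.** The C–CHO bond of 31 is cut to give phenol 30, which comes from silyl ether 29. The forward reaction must choose the ring A position beside the CH2 group over the one between the oxygens, and must ignore four other electron-rich rings; a phenol-directed formylation answers the second demand and the para relation to the furan 1 oxygen the first.

**Furan 1.** The C-3–C-2 bond of 29 is cut in the same way: hydrazone 27 and diazo compound 28 come from ketone 26, the 4-methoxybenzyl ether of hydroxy ketone 24 and alcohol 25. Tricycle 24 has one stereocentre and no heterocycle. The forward insertion must set C-3 against a CH(aryl) centre four atoms away, which is why a chiral catalyst is used and not substrate bias alone.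

**Ring A (key cut).** In 24, four of the six ring A bonds are cut, leading to diazo ketone 14 and ynol ether 19. The neighbouring option, a preformed resorcinol that receives three adjacent carbon substituents by electrophilic substitution, would pit ring A against ring B and the dimethoxyphenyl group, and would not tell the two oxygens apart. The benzannulation gives the full pattern in one step and leaves one oxygen as a free phenol beside the ketone and the other as a silyl ether. 14 is bicyclic and has a single stereocentre. The forward step must be regioselective only.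

**Diazo ketone.** 14 is traced to methyl ketone 12 by diazo transfer through 13. Acylation of diazomethane is avoided because the C6=C7 bond, activated by two carbonyl groups, would undergo dipolar cycloaddition. The acetyl group of 12 is cut at C-7: enol triflate 10 is coupled with an acetyl anion equivalent (11), and 10 comes from 1,3-diketone 9.

**Seven-membered ring.** The C6–C7 bond of 9 is cut: the enolate of the aryl methyl ketone in 8 acylates a Weinreb amide. The ring B carbon that bears the ketone is meta to both methoxy groups, so Friedel–Crafts acylation cannot form the aryl–CO bond. The acetyl group is therefore put on by cross-coupling of aryl triflate 6 (through 7), and 6 comes from phenol 5 and lactone 4. In effect the lactone oxygen of 4 holds the place of the carbonyl carbon.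

**CH(aryl) centre.** The methine of 4 lies between two ortho-substituted arenes, which makes an asymmetric C–C bond-forming conjugate addition unattractive. The C–H bond is cut instead: hydride is delivered by a chiral copper hydride to coumarin 3, whose lactone ring fixes the alkene geometry. 3 comes from phenol 1 and keto ester 2 by Pechmann condensation.

**Ynol ether.** 19 is cut at O–Si and at the alkyne: ethyl formate 15 and dibromomethane 16 give ynolate 18, which silyl triflate 17 traps on oxygen.

## Roads not taken

**Alternative 1:** The cut is the ring A–C-3′ bond of furan 2, made by ring contraction. A 3-diazoflavanone A1 is irradiated in an alcohol; the aryl carbon migrates from the carbonyl to the carbene carbon, the pyranone shrinks to a dihydrofuran, and the ketene is caught as ester A2, which base equilibrates to trans.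
- Merits: flavanones are close to commercial chalcones, the O-benzylic centre exists before the rearrangement, trans geometry comes from simple equilibration, and no metal catalyst is needed.
- Weak points for 41: the carbon that must carry the 3,5-dioxygenated aryl ring arrives as an ester, so an arene has to replace a carboxyl group at a stereocentre. The oxygen at C-4 of A2 sits where ring A needs its CH2 substituent and must be exchanged for carbon. The seven-membered ring, furan 1 and three stereocentres are still to come on a ring that would then be substituted position by position. A diazo ketone with an aryloxy group on the next carbon can also open by β-elimination.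
- Comparison: both plans rest on a Wolff rearrangement. Alternative 1 is the cheaper way to a trans-dihydrobenzofuran as such, with fewer steps than the six that furan 2 costs here. The chosen plan sets against this that its Wolff step delivers all six ring A positions at once with the oxygens differentiated, and that the C-3′ aryl group is a native part of the carbene precursor.

**Alternative 2:** The cut is the C-3′–C-2′ and O–C-2′ pair of furan 2. An ortho-hydroxy diaryl carbinol A3 is converted by base to its ortho-quinone methide; the ylide of benzylic sulfonium salt A4 adds to the methide carbon and the phenoxide displaces the sulfide, giving nonamethyl ether A5 (identical with 40).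
- Merits: two bonds in one step, trans geometry directly, no condensation at a hindered ketone, and three steps from the phenol instead of six.
- Weak points: a carbinol is a poor quinone methide precursor under carbonate and may need a leaving group. The two new centres form far from every existing centre, so facial selectivity rests on a chiral ylide or on separation. The step is an endgame that presupposes ring A, the seven-membered ring and furan 1.
- Comparison: for furan 2 alone this road is shorter than the chosen one. The chosen plan sets catalyst control of C-3′ against it, and keeps this annulation as the fallback should the hindered hydrazone not form.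

**Alternative 3:** The cut is the bond between C-3 of a 2-arylbenzofuran and ring B. Aryl bromide A6 is cyclised by palladium-catalysed direct arylation (concerted metalation–deprotonation) to the benzofuran-fused dibenzocycloheptane A7, and the benzofuran C2=C3 bond is then reduced to the trans-dihydrofuran.
- Merits: convergent, built on robust cross-coupling, ring A comes from a simple resorcinol-derived benzofuran, and the CH(aryl) centre could come from the same asymmetric reduction used here. Up to the core it is probably the shortest route.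
- Weak points: the C2=C3 bond of A7 is tetrasubstituted, fully arylated and part of an aromatic ring. Catalytic hydrogenation would be slow, cis-selective and liable to hydrogenolyse the benzylic C–O bond; ionic reduction needs acid. C-3 would have to be set against the CH(aryl) centre with no handle. Furan 2 and a regioselective functionalisation of ring A remain.
- Comparison: Alternative 3 is shorter and more convergent to the tetracycle. The chosen plan creates C-3 as an sp3 centre in a catalyst-controlled C–H insertion, not by dearomatisation, and its benzannulation marks the furan 2 oxygen as the only silyl ether.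

Key step: step 11

Assumption: the ligand hand in step 2 and the R/S labels of the dirhodium catalysts in steps 14 and 21 are written for definiteness; the hand that gives the drawn configuration is meant, and the two insertions need opposite hands because the two dihydrofurans have opposite local configuration.

## Route

Step 1
Reactants: 1 3,5-dimethoxyphenol; 2 ethyl 3-(2,4-dimethoxyphenyl)-3-oxopropanoate
Product: 3 4-(2,4-dimethoxyphenyl)-5,7-dimethoxy-2H-chromen-2-one
Conditions: CF3CO2H, 60 °C
Reagents that add atoms: none
Why: Pechmann condensation: the protonated keto ester attacks the phenol ortho to OH (both ortho sites are equivalent and activated by the methoxy groups) and lactonisation with loss of ethanol and water gives the 4-arylcoumarin; no stereocentre is formed.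

Step 2
Reactants: 3 4-(2,4-dimethoxyphenyl)-5,7-dimethoxy-2H-chromen-2-one
Product: 4 (4R)-4-(2,4-dimethoxyphenyl)-5,7-dimethoxychroman-2-one
Conditions: Cu(OAc)2·H2O (cat.), (R)-DTBM-SEGPHOS (cat.), (EtO)2MeSiH, t-BuOH, toluene, rt
Reagents that add atoms: none
Why: Asymmetric CuH conjugate reduction of a β,β-diaryl enoate whose geometry is fixed by the lactone ring; the ligated copper hydride delivers H to C-4 from one face and sets the CH(aryl) centre (R), a small nucleophile being chosen because this carbon is flanked by two ortho-substituted arenes.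

Step 3
Reactants: 4 (4R)-4-(2,4-dimethoxyphenyl)-5,7-dimethoxychroman-2-one
Product: 5 (3R)-3-(2,4-dimethoxyphenyl)-3-(2-hydroxy-4,6-dimethoxyphenyl)-N-methoxy-N-methylpropanamide
Conditions: MeNH(OMe)·HCl, AlMe3, CH2Cl2, 0 °C → rt; aq. HCl
Reagents that add atoms: N,O-dimethylhydroxylamine hydrochloride, CNOC.Cl
Why: Weinreb amide formation by aluminium amide aminolysis of the aryl ester opens the lactone, frees the phenol and gives an acyl donor that does not relactonise; the stereocentre is not touched.

Step 4
Reactants: 5 (3R)-3-(2,4-dimethoxyphenyl)-3-(2-hydroxy-4,6-dimethoxyphenyl)-N-methoxy-N-methylpropanamide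
Product: 6 2-[(1R)-1-(2,4-dimethoxyphenyl)-3-[methoxy(methyl)amino]-3-oxopropyl]-3,5-dimethoxyphenyl trifluoromethanesulfonate
Conditions: Tf2O, pyridine, CH2Cl2, 0 °C
Reagents that add atoms: trifluoromethanesulfonic anhydride, O=S(=O)(OS(=O)(=O)C(F)(F)F)C(F)(F)F
Why: O-sulfonylation of the phenol turns the former lactone oxygen into a leaving group, so that ring B can receive carbon at a position that electrophilic acylation cannot reach.

Step 5
Reactants: 6 2-[(1R)-1-(2,4-dimethoxyphenyl)-3-[methoxy(methyl)amino]-3-oxopropyl]-3,5-dimethoxyphenyl trifluoromethanesulfonate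
Product: 8 (3R)-3-(2-acetyl-4,6-dimethoxyphenyl)-3-(2,4-dimethoxyphenyl)-N-methoxy-N-methylpropanamide, via 1-ethoxyvinyl arene 7 (not isolated)
Conditions: Bu3SnC(OEt)=CH2, Pd(PPh3)4 (cat.), LiCl, dioxane, 100 °C; then 1 M HCl, THF, rt
Reagents that add atoms: tributyl(1-ethoxyvinyl)stannane, CCCC[Sn](CCCC)(CCCC)C(=C)OCC; water, O
Why: Stille coupling of the aryl triflate with an acetyl anion equivalent followed by enol ether hydrolysis installs the acetyl group; the Weinreb amide is inert to both operations.

Step 6
Reactants: 8 (3R)-3-(2-acetyl-4,6-dimethoxyphenyl)-3-(2,4-dimethoxyphenyl)-N-methoxy-N-methylpropanamide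
Product: 9 (9R)-9-(2,4-dimethoxyphenyl)-1,3-dimethoxy-8,9-dihydro-5H-benzo[7]annulene-5,7(6H)-dione
Conditions: LiHMDS (2.5 equiv), THF, −78 → 0 °C; aq. NH4Cl
Reagents that add atoms: none
Why: Intramolecular Claisen-type acylation: the methyl ketone, the most acidic site, is enolised and attacks the Weinreb amide to close the seven-membered ring as a 1,3-diketone, whose deprotonation makes the step irreversible; the diaryl methine is not acidic enough to be affected.

Step 7
Reactants: 9 (9R)-9-(2,4-dimethoxyphenyl)-1,3-dimethoxy-8,9-dihydro-5H-benzo[7]annulene-5,7(6H)-dione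
Product: 10 (9R)-9-(2,4-dimethoxyphenyl)-1,3-dimethoxy-5-oxo-8,9-dihydro-5H-benzo[7]annulen-7-yl trifluoromethanesulfonate
Conditions: Tf2O, Et3N, CH2Cl2, −78 °C
Reagents that add atoms: trifluoromethanesulfonic anhydride, O=S(=O)(OS(=O)(=O)C(F)(F)F)C(F)(F)F
Why: Enol triflate formation from a 1,3-diketone; sulfonylation is expected on the oxygen of the aliphatic carbonyl (C-7), leaving the aryl ketone at C-5 conjugated with ring B as is usual for aroylacetone-type diketones.

Step 8
Reactants: 10 (9R)-9-(2,4-dimethoxyphenyl)-1,3-dimethoxy-5-oxo-8,9-dihydro-5H-benzo[7]annulen-7-yl trifluoromethanesulfonate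
Product: 12 (9R)-7-acetyl-9-(2,4-dimethoxyphenyl)-1,3-dimethoxy-8,9-dihydro-5H-benzo[7]annulen-5-one, via ethoxydiene 11 (not isolated)
Conditions: Bu3SnC(OEt)=CH2, Pd(PPh3)4 (cat.), LiCl, THF, 60 °C; then 1 M HCl, rt
Reagents that add atoms: tributyl(1-ethoxyvinyl)stannane, CCCC[Sn](CCCC)(CCCC)C(=C)OCC; water, O
Why: Stille coupling of a β-triflyloxy enone (a vinylogous acyl triflate, fast in oxidative addition) and enol ether hydrolysis give the cross-conjugated acetyl enone needed for diazo transfer.

Step 9
Reactants: 12 (9R)-7-acetyl-9-(2,4-dimethoxyphenyl)-1,3-dimethoxy-8,9-dihydro-5H-benzo[7]annulen-5-one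
Product: 14 (9R)-7-(diazoacetyl)-9-(2,4-dimethoxyphenyl)-1,3-dimethoxy-8,9-dihydro-5H-benzo[7]annulen-5-one, via trifluoroacetyl diketone 13 (not isolated)
Conditions: LiHMDS, THF, −78 °C; CF3CO2CH2CF3; then MsN3, Et3N, H2O, MeCN, rt
Reagents that add atoms: methanesulfonyl azide, CS(=O)(=O)N=[N+]=[N-]; 2,2,2-trifluoroethyl trifluoroacetate, O=C(OCC(F)(F)F)C(F)(F)F (its acyl group is carried by 13 only)
Why: Detrifluoroacetylative diazo transfer: kinetic enolisation of the methyl group, trifluoroacetylation and Regitz-type transfer with loss of the activating group give the diazomethyl ketone without exposing the doubly activated C6=C7 bond to diazomethane, which would add to it.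

Step 10
Reactants: 15 ethyl formate; 16 dibromomethane; 17 triisopropylsilyl trifluoromethanesulfonate
Product: 19 (triisopropylsilyloxy)acetylene, via lithium ethynolate 18 (not isolated)
Conditions: LiTMP (2 equiv), THF, −78 °C; n-BuLi, −78 °C → rt; then 17, −78 → 0 °C
Reagents that add atoms: none
Why: Kowalski ynolate synthesis: dibromomethyllithium adds to the ester, the dibromo enolate undergoes bromine–lithium exchange and the carbenoid rearranges (here by 1,2-hydride shift) to the ynolate, which the bulky, hard silyl triflate traps on oxygen.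

Step 11
Reactants: 14 (9R)-7-(diazoacetyl)-9-(2,4-dimethoxyphenyl)-1,3-dimethoxy-8,9-dihydro-5H-benzo[7]annulen-5-one; 19 (triisopropylsilyloxy)acetylene
Product: 24 (10R)-10-(2,4-dimethoxyphenyl)-4-hydroxy-7,9-dimethoxy-2-(triisopropylsilyloxy)-10,11-dihydro-5H-dibenzo[a,d][7]annulen-5-one, via vinylketene 20 (not isolated), via vinylcyclobutenone 21 (not isolated), via dienylketene 22 (not isolated), via cyclohexadienone 23 (not isolated)
Conditions: hν (450 W medium-pressure Hg lamp, Pyrex filter), ClCH2CH2Cl, rt; then 80 °C
Reagents that add atoms: none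
Why: Danheiser benzannulation: photochemical Wolff rearrangement of 14 moves the cycloheptenyl carbon from the carbonyl to the diazo carbon and gives vinylketene 20. The ynol ether adds to the ketene C=C bond in a [2+2] cycloaddition with its nucleophilic CH terminus on the ketene carbonyl carbon, giving 21. Four-electron conrotatory opening gives dienylketene 22, and six-electron disrotatory closure onto C-6 of the former cycloheptenone forms ring A as 23, a six-membered ring closed by electrocyclisation and fused to the seven-membered ring; 23 tautomerises at once because its ring-fusion hydrogen lies between two carbonyl groups. The closest known reaction type is the benzannulation of cycloalkenyl diazomethyl ketones with siloxyalkynes, applied here to a benzo-fused cycloheptadienone. No stereocentre is created and the CH(aryl) centre is carried through. The only selectivity needed is regiochemical and is fixed by ketene and ynol ether polarity: the silyloxy carbon ends meta to the new hydroxyl, the free OH lies beside the C-5 ketone for furan 1 and the silyl ether marks the oxygen of furan 2. The diazoacetyl group is trans to the C-5 carbonyl across C6=C7, so that ketone cannot capture the ketene, and the hydrogen-bonded product phenol is a poor ketene trap.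

Step 12
Reactants: 24 (10R)-10-(2,4-dimethoxyphenyl)-4-hydroxy-7,9-dimethoxy-2-(triisopropylsilyloxy)-10,11-dihydro-5H-dibenzo[a,d][7]annulen-5-one; 25 4-methoxybenzyl alcohol
Product: 26 (10R)-10-(2,4-dimethoxyphenyl)-7,9-dimethoxy-4-(4-methoxybenzyloxy)-2-(triisopropylsilyloxy)-10,11-dihydro-5H-dibenzo[a,d][7]annulen-5-one
Conditions: PPh3, DIAD, THF, 0 °C → rt
Reagents that add atoms: none
Why: Mitsunobu etherification of the acidic, ketone-chelated phenol under neutral conditions that spare the aryl silyl ether; the benzylic CH2 introduced here becomes C-2 of furan 1.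

Step 13
Reactants: 26 (10R)-10-(2,4-dimethoxyphenyl)-7,9-dimethoxy-4-(4-methoxybenzyloxy)-2-(triisopropylsilyloxy)-10,11-dihydro-5H-dibenzo[a,d][7]annulen-5-one
Product: 27 hydrazone of 26 at C-5
Conditions: N2H4·H2O, AcOH (cat.), EtOH, 80 °C
Reagents that add atoms: hydrazine, NN
Why: Hydrazone formation by condensation at the diaryl ketone; the dibenzosuberone carbonyl is hindered but twisted out of conjugation, which helps attack.

Step 14
Reactants: 27 hydrazone of 26 at C-5
Product: 29 furan 1 cis-dihydrobenzofuran silyl ether (C-2 S; C-3 R; CH(aryl) R), via diazo compound 28 (not isolated)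
Conditions: MnO2, CH2Cl2, rt; filtration; Rh2(R-PTAD)4 (1 mol %), CH2Cl2, 0 °C
Reagents that add atoms: none
Why: Oxidation gives the diaryldiazomethane and the chiral dirhodium carboxylate forms a donor/donor carbene that inserts into the neighbouring O–CH2 bond (intramolecular 1,5 C–H insertion) to close furan 1. C-3 (R) is set by the catalyst, whose hand is chosen to reinforce any bias from the CH(aryl) centre; C-2 forms cis (kinetic) and is corrected in step 22.

Step 15
Reactants: 29 furan 1 cis-dihydrobenzofuran silyl ether
Product: 30 furan 1 cis-dihydrobenzofuran phenol (free OH at the ring A oxygen destined for furan 2)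
Conditions: TBAF, THF, 0 °C
Reagents that add atoms: none
Why: Fluoride cleavage of the aryl silyl ether unmasks the single phenol that directs the next C–C bond formation.

Step 16
Reactants: 30 furan 1 cis-dihydrobenzofuran phenol
Product: 31 salicylaldehyde (CHO on the ring A carbon between the OH-bearing carbon and the CH2-bearing carbon)
Conditions: MgCl2, Et3N, (CH2O)n, MeCN, reflux
Reagents that add atoms: formaldehyde (as paraformaldehyde), C=O
Why: Casnati–Skattebøl ortho-formylation: the magnesium phenoxide delivers formaldehyde to its own ring only and a second equivalent oxidises the benzylic alkoxide. Of the two ortho positions the one para to the furan 1 oxygen is the more nucleophilic, as in orcinol monoethers, and the other electron-rich rings are not touched.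

Step 17
Reactants: 31 salicylaldehyde; 32 2,4-dimethoxybenzyl alcohol
Product: 33 2,4-dimethoxybenzyl ether of 31
Conditions: PPh3, DIAD, THF, 0 °C → rt
Reagents that add atoms: none
Why: Mitsunobu etherification of the salicylaldehyde phenol avoids the labile 2,4-dimethoxybenzyl halide and places the C–H bonds for the second insertion.

Step 18
Reactants: 33 2,4-dimethoxybenzyl ether of 31; 34 3,5-dimethoxyphenylmagnesium chloride (solution in THF)
Product: 35 diaryl carbinol (both carbinol epimers)
Conditions: THF, −78 → 0 °C; aq. NH4Cl
Reagents that add atoms: none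
Why: 1,2-Addition of an aryl Grignard reagent to the only carbonyl group; the carbinol centre is formed without control because it is oxidised in the next step.

Step 19
Reactants: 35 diaryl carbinol
Product: 36 diaryl ketone (3,5-dimethoxybenzoyl group on ring A)
Conditions: Dess–Martin periodinane, NaHCO3, CH2Cl2, rt
Reagents that add atoms: none
Why: Dess–Martin oxidation of the diaryl carbinol under buffered, non-acidic conditions that leave both benzylic ethers intact.

Step 20
Reactants: 36 diaryl ketone
Product: 37 hydrazone of 36
Conditions: N2H4 (anhydrous), AcOH (cat.), n-BuOH, 110 °C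
Reagents that add atoms: hydrazine, NN
Why: Condensation of hydrazine with the di-ortho-substituted diaryl ketone, driven by heat and excess reagent; the existing dihydrofuran is stable to base and nucleophile.

Step 21
Reactants: 37 hydrazone of 36
Product: 39 bis-cis nonamethyl ether (furan 1: C-2 S, C-3 R; furan 2: C-2′ R, C-3′ S; CH(aryl) R), via diazo compound 38 (not isolated)
Conditions: MnO2, CH2Cl2, rt; filtration; Rh2(S-PTAD)4 (1 mol %), CH2Cl2, 0 °C
Reagents that add atoms: none
Why: The same oxidation and donor/donor carbene 1,5 C–H insertion as in step 14 closes furan 2; the mirror-image catalyst is used because C-3′ (S) has the opposite local sense to C-3, and no resident centre is near enough to interfere.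

Step 22
Reactants: 39 bis-cis nonamethyl ether
Product: 40 all-trans nonamethyl ether of the target (furan 1: 2R,3R; furan 2: 2′S,3′S; CH(aryl) R)
Conditions: CF3CO2H, CH2Cl2, 0 °C → rt
Reagents that add atoms: none
Why: Acid-catalysed epimerisation: each O-benzylic C-2 ionises reversibly to a cation stabilised by its para- or ortho/para-methoxyaryl group and recloses to the more stable 2,3-trans dihydrobenzofuran, while C-3, C-3′ and the CH(aryl) centre cannot ionise and are retained.

Step 23
Reactants: 40 all-trans nonamethyl ether of the target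
Product: 41 CNP0283541.1
Conditions: BBr3, CH2Cl2, −78 °C → rt; then H2O
Reagents that add atoms: none
Why: Lewis-acid O-demethylation of the nine aryl methyl ethers (bromide attack on the boron-complexed ether); the dihydrofurans are already in their thermodynamic trans form, so reversible C–O ionisation returns the same isomers.

## Compound list

1 | 3,5-dimethoxyphenol | COc1cc(O)cc(OC)c1 | starting material
2 | ethyl 3-(2,4-dimethoxyphenyl)-3-oxopropanoate | CCOC(=O)CC(=O)c1ccc(OC)cc1OC | starting material
3 | 4-(2,4-dimethoxyphenyl)-5,7-dimethoxy-2H-chromen-2-one | O=C1C=C(c2ccc(OC)cc2OC)c2c(OC)cc(OC)cc2O1 | intermediate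
4 | (4R)-4-(2,4-dimethoxyphenyl)-5,7-dimethoxychroman-2-one | O=C1C[C@H](c2ccc(OC)cc2OC)c2c(OC)cc(OC)cc2O1 | intermediate
5 | (3R)-3-(2,4-dimethoxyphenyl)-3-(2-hydroxy-4,6-dimethoxyphenyl)-N-methoxy-N-methylpropanamide | CON(C)C(=O)C[C@H](c1ccc(OC)cc1OC)c1c(O)cc(OC)cc1OC | intermediate
6 | 2-[(1R)-1-(2,4-dimethoxyphenyl)-3-[methoxy(methyl)amino]-3-oxopropyl]-3,5-dimethoxyphenyl trifluoromethanesulfonate | CON(C)C(=O)C[C@H](c1ccc(OC)cc1OC)c1c(OS(=O)(=O)C(F)(F)F)cc(OC)cc1OC | intermediate
7 | (3R)-3-(2,4-dimethoxyphenyl)-3-[2-(1-ethoxyvinyl)-4,6-dimethoxyphenyl]-N-methoxy-N-methylpropanamide | C=C(OCC)c1cc(OC)cc(OC)c1[C@H](CC(=O)N(C)OC)c1ccc(OC)cc1OC | intermediate (not isolated)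
8 | (3R)-3-(2-acetyl-4,6-dimethoxyphenyl)-3-(2,4-dimethoxyphenyl)-N-methoxy-N-methylpropanamide | CC(=O)c1cc(OC)cc(OC)c1[C@H](CC(=O)N(C)OC)c1ccc(OC)cc1OC | intermediate
9 | (9R)-9-(2,4-dimethoxyphenyl)-1,3-dimethoxy-8,9-dihydro-5H-benzo[7]annulene-5,7(6H)-dione | O=C1CC(=O)c2cc(OC)cc(OC)c2[C@@H](c2ccc(OC)cc2OC)C1 | intermediate
10 | (9R)-9-(2,4-dimethoxyphenyl)-1,3-dimethoxy-5-oxo-8,9-dihydro-5H-benzo[7]annulen-7-yl trifluoromethanesulfonate | O=C1C=C(OS(=O)(=O)C(F)(F)F)C[C@H](c2ccc(OC)cc2OC)c2c(OC)cc(OC)cc21 | intermediate
11 | (9R)-9-(2,4-dimethoxyphenyl)-7-(1-ethoxyvinyl)-1,3-dimethoxy-8,9-dihydro-5H-benzo[7]annulen-5-one | C=C(OCC)C1=CC(=O)c2cc(OC)cc(OC)c2[C@@H](c2ccc(OC)cc2OC)C1 | intermediate (not isolated)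
12 | (9R)-7-acetyl-9-(2,4-dimethoxyphenyl)-1,3-dimethoxy-8,9-dihydro-5H-benzo[7]annulen-5-one | CC(=O)C1=CC(=O)c2cc(OC)cc(OC)c2[C@@H](c2ccc(OC)cc2OC)C1 | intermediate
13 | 1-[(9R)-9-(2,4-dimethoxyphenyl)-1,3-dimethoxy-5-oxo-8,9-dihydro-5H-benzo[7]annulen-7-yl]-4,4,4-trifluorobutane-1,3-dione | O=C(CC(=O)C(F)(F)F)C1=CC(=O)c2cc(OC)cc(OC)c2[C@@H](c2ccc(OC)cc2OC)C1 | intermediate (not isolated)
14 | (9R)-7-(diazoacetyl)-9-(2,4-dimethoxyphenyl)-1,3-dimethoxy-8,9-dihydro-5H-benzo[7]annulen-5-one | [N-]=[N+]=CC(=O)C1=CC(=O)c2cc(OC)cc(OC)c2[C@@H](c2ccc(OC)cc2OC)C1 | intermediate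
15 | ethyl formate | CCOC=O | starting material
16 | dibromomethane | BrCBr | starting material
17 | triisopropylsilyl trifluoromethanesulfonate | CC(C)[Si](OS(=O)(=O)C(F)(F)F)(C(C)C)C(C)C | starting material
18 | lithium ethynolate | [Li+].[O-]C#C | intermediate (not isolated)
19 | (triisopropylsilyloxy)acetylene | C#CO[Si](C(C)C)(C(C)C)C(C)C | intermediate
20 | vinylketene: 2-[(9R)-9-(2,4-dimethoxyphenyl)-1,3-dimethoxy-5-oxo-8,9-dihydro-5H-benzo[7]annulen-7-yl]ethenone | O=C=CC1=CC(=O)c2cc(OC)cc(OC)c2[C@@H](c2ccc(OC)cc2OC)C1 | intermediate (not isolated)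
21 | vinylcyclobutenone: 4-[(9R)-9-(2,4-dimethoxyphenyl)-1,3-dimethoxy-5-oxo-8,9-dihydro-5H-benzo[7]annulen-7-yl]-3-(triisopropylsilyloxy)cyclobut-2-en-1-one (ring CH unspecified) | O=C1C=C(O[Si](C(C)C)(C(C)C)C(C)C)C1C1=CC(=O)c2cc(OC)cc(OC)c2[C@@H](c2ccc(OC)cc2OC)C1 | intermediate (not isolated)
22 | dienylketene: (3E)-4-[(9R)-9-(2,4-dimethoxyphenyl)-1,3-dimethoxy-5-oxo-8,9-dihydro-5H-benzo[7]annulen-7-yl]-3-(triisopropylsilyloxy)buta-1,3-dien-1-one | O=C=C/C(O[Si](C(C)C)(C(C)C)C(C)C)=C\C1=CC(=O)c2cc(OC)cc(OC)c2[C@@H](c2ccc(OC)cc2OC)C1 | intermediate (not isolated)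
23 | cyclohexa-2,4-dienone tautomer of 24 (ring A not yet aromatic; H on the ring-fusion carbon next to C-5) | O=C1C=C(O[Si](C(C)C)(C(C)C)C(C)C)C=C2C[C@H](c3ccc(OC)cc3OC)c3c(OC)cc(OC)cc3C(=O)C12 | intermediate (not isolated)
24 | (10R)-10-(2,4-dimethoxyphenyl)-4-hydroxy-7,9-dimethoxy-2-(triisopropylsilyloxy)-10,11-dihydro-5H-dibenzo[a,d][7]annulen-5-one | Oc1cc(O[Si](C(C)C)(C(C)C)C(C)C)cc2c1C(=O)c1cc(OC)cc(OC)c1[C@@H](c1ccc(OC)cc1OC)C2 | intermediate
25 | 4-methoxybenzyl alcohol | COc1ccc(CO)cc1 | starting material
26 | (10R)-10-(2,4-dimethoxyphenyl)-7,9-dimethoxy-4-(4-methoxybenzyloxy)-2-(triisopropylsilyloxy)-10,11-dihydro-5H-dibenzo[a,d][7]annulen-5-one | COc1ccc(COc2cc(O[Si](C(C)C)(C(C)C)C(C)C)cc3c2C(=O)c2cc(OC)cc(OC)c2[C@@H](c2ccc(OC)cc2OC)C3)cc1 | intermediate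
27 | hydrazone of 26 at C-5 | COc1ccc(COc2cc(O[Si](C(C)C)(C(C)C)C(C)C)cc3c2C(=NN)c2cc(OC)cc(OC)c2[C@@H](c2ccc(OC)cc2OC)C3)cc1 | intermediate
28 | 5-diazo compound from 27 | COc1ccc(COc2cc(O[Si](C(C)C)(C(C)C)C(C)C)cc3c2C(=[N+]=[N-])c2cc(OC)cc(OC)c2[C@@H](c2ccc(OC)cc2OC)C3)cc1 | intermediate (not isolated)
29 | furan 1 cis-dihydrobenzofuran silyl ether: former C-5 (now C-3, R) bonded to the former benzylic CH2 (now C-2, S, bearing 4-methoxyphenyl cis to ring B); OSi(i-Pr)3 retained; CH(aryl) R | COc1ccc([C@H]2Oc3cc(O[Si](C(C)C)(C(C)C)C(C)C)cc4c3[C@H]2c2cc(OC)cc(OC)c2[C@@H](c2ccc(OC)cc2OC)C4)cc1 | intermediate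
30 | phenol from 29 (OH in place of OSi(i-Pr)3) | COc1ccc([C@H]2Oc3cc(O)cc4c3[C@H]2c2cc(OC)cc(OC)c2[C@@H](c2ccc(OC)cc2OC)C4)cc1 | intermediate
31 | salicylaldehyde from 30 (CHO on the ring A carbon between C–OH and C–CH2) | COc1ccc([C@H]2Oc3cc(O)c(C=O)c4c3[C@H]2c2cc(OC)cc(OC)c2[C@@H](c2ccc(OC)cc2OC)C4)cc1 | intermediate
32 | 2,4-dimethoxybenzyl alcohol | COc1ccc(CO)c(OC)c1 | starting material
33 | 2,4-dimethoxybenzyl ether of 31 | COc1ccc([C@H]2Oc3cc(OCc5ccc(OC)cc5OC)c(C=O)c4c3[C@H]2c2cc(OC)cc(OC)c2[C@@H](c2ccc(OC)cc2OC)C4)cc1 | intermediate
34 | 3,5-dimethoxyphenylmagnesium chloride | COc1cc(OC)cc([Mg]Cl)c1 | starting material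
35 | diaryl carbinol from 33 (CH(OH)(3,5-dimethoxyphenyl) on ring A; both epimers) | COc1ccc([C@H]2Oc3cc(OCc5ccc(OC)cc5OC)c(C(O)c5cc(OC)cc(OC)c5)c4c3[C@H]2c2cc(OC)cc(OC)c2[C@@H](c2ccc(OC)cc2OC)C4)cc1 | intermediate
36 | diaryl ketone from 35 (3,5-dimethoxybenzoyl on ring A) | COc1ccc([C@H]2Oc3cc(OCc5ccc(OC)cc5OC)c(C(=O)c5cc(OC)cc(OC)c5)c4c3[C@H]2c2cc(OC)cc(OC)c2[C@@H](c2ccc(OC)cc2OC)C4)cc1 | intermediate
37 | hydrazone of 36 | COc1ccc([C@H]2Oc3cc(OCc5ccc(OC)cc5OC)c(C(=NN)c5cc(OC)cc(OC)c5)c4c3[C@H]2c2cc(OC)cc(OC)c2[C@@H](c2ccc(OC)cc2OC)C4)cc1 | intermediate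
38 | diazo compound from 37 | COc1ccc([C@H]2Oc3cc(OCc5ccc(OC)cc5OC)c(C(=[N+]=[N-])c5cc(OC)cc(OC)c5)c4c3[C@H]2c2cc(OC)cc(OC)c2[C@@H](c2ccc(OC)cc2OC)C4)cc1 | intermediate (not isolated)
39 | bis-cis nonamethyl ether (furan 1: 2S,3R; furan 2: 2′R,3′S; CH(aryl) R) | COc1ccc([C@H]2Oc3cc4c(c5c3[C@H]2c2cc(OC)cc(OC)c2[C@@H](c2ccc(OC)cc2OC)C5)[C@H](c2cc(OC)cc(OC)c2)[C@H](c2ccc(OC)cc2OC)O4)cc1 | intermediate
40 | all-trans nonamethyl ether of the target (furan 1: 2R,3R; furan 2: 2′S,3′S; CH(aryl) R) | COc1ccc([C@@H]2Oc3cc4c(c5c3[C@H]2c2cc(OC)cc(OC)c2[C@@H](c2ccc(OC)cc2OC)C5)[C@H](c2cc(OC)cc(OC)c2)[C@@H](c2ccc(OC)cc2OC)O4)cc1 | intermediate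
41 | CNP0283541.1 | Oc1ccc([C@@H]2Oc3cc4c(c5c3[C@H]2c2cc(O)cc(O)c2[C@@H](c2ccc(O)cc2O)C5)[C@H](c2cc(O)cc(O)c2)[C@@H](c2ccc(O)cc2O)O4)cc1 | target

## Step count and least certain steps

Total: 23 steps. Longest linear sequence: 22 steps (steps 1–9 and 11–23); step 10 is a one-step branch.

**Step 11 (key step).** The aryl enone chromophore of 14 may compete for light (E/Z isomerisation of the cycloheptenone double bond, [2+2] dimerisation). The excited diazo ketone may lose nitrogen to a free carbene instead of rearranging in concert. Unreacted ketene may acylate the product phenol. The fallback generates the same vinylketene 20 without light. It sets out from enol triflate 10. Negishi coupling with the Reformatsky reagent BrZnCH2CO2t-Bu (Pd(PPh3)4, THF) should give tert-butyl ester F1, CF3CO2H the acid F2, and (COCl)2 the acid chloride F3. Slow addition of F3 to Et3N and 19 in toluene at rt dehydrochlorinates it to 20, which is trapped as 21; heating to 80 °C after all acid chloride is consumed completes the sequence and rejoins the route at 24.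

**Step 7.** Sulfonylation may occur on the aryl-side oxygen or on both, so that the leaving group ends at C-5 instead of C-7. The fallback sets out from diketone 9 and uses acid-catalysed exchange, not enolate O-sulfonylation, to fix the position. HC(OMe)3 and TsOH in MeOH should place the methoxy group at the more electrophilic aliphatic carbonyl carbon and give β-methoxy enone F4. Conjugate addition–elimination with (CH2=C(OEt))2CuLi (from 1-ethoxyvinyllithium and CuI) gives 11 and, after acid, rejoins at 12.

**Step 9.** The base may remove a γ-hydrogen at C-8 instead of a methyl hydrogen. That leads to migration of the double bond and, through the deconjugated isomer, to loss of configuration at the CH(aryl) carbon. The enolate or the amide base may also add to the ene-dione. The fallback sets out from 10 and needs no ketone enolate. After the Stille coupling to 11, NBS in wet THF should give bromomethyl ketone F5; N,N′-ditosylhydrazine and DBU at 0 °C then form the diazo group by substitution and double sulfinate elimination, rejoining at 14.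

**Step 10.** The formate adduct may collapse early and take up a second dibromomethyllithium, or the ynolate may be silylated on carbon to give a silylketene. The fallback sets out from 17 and acetylene. Deprotonation (n-BuLi, THF, −78 °C) gives lithium acetylide F6, which is oxidised with LiOOt-Bu to ynolate 18 and silylated with 17, rejoining at 19.

**Step 20.** The ketone of 36 is flanked on ring A by the benzyloxy group and the CH2 of the seven-membered ring; condensation may stall, and prolonged heating with hydrazine may attack the benzylic ether. The fallback changes the way furan 2 is closed and sets out from aldehyde 31. Excess 34 gives ortho-hydroxy diaryl carbinol F7. Cs2CO3 and (2,4-dimethoxybenzyl)dimethylsulfonium tetrafluoroborate in CH2Cl2 should convert it through its ortho-quinone methide, by ylide addition and O-alkylative closure, into the 2′,3′-trans dihydrofuran F8 (furan 1 still cis). F8 enters step 22 and rejoins at 40. The price is that facial selectivity at C-3′ then rests on the distant core, and the C-3′ epimer would have to be separated.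

## Further compounds

F1 | step 11 | tert-butyl 2-[(9R)-9-(2,4-dimethoxyphenyl)-1,3-dimethoxy-5-oxo-8,9-dihydro-5H-benzo[7]annulen-7-yl]acetate | CC(C)(C)OC(=O)CC1=CC(=O)c2cc(OC)cc(OC)c2[C@@H](c2ccc(OC)cc2OC)C1
F2 | step 11 | 2-[(9R)-9-(2,4-dimethoxyphenyl)-1,3-dimethoxy-5-oxo-8,9-dihydro-5H-benzo[7]annulen-7-yl]acetic acid | OC(=O)CC1=CC(=O)c2cc(OC)cc(OC)c2[C@@H](c2ccc(OC)cc2OC)C1
F3 | step 11 | 2-[(9R)-9-(2,4-dimethoxyphenyl)-1,3-dimethoxy-5-oxo-8,9-dihydro-5H-benzo[7]annulen-7-yl]acetyl chloride | ClC(=O)CC1=CC(=O)c2cc(OC)cc(OC)c2[C@@H](c2ccc(OC)cc2OC)C1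
F4 | step 7 | (9R)-9-(2,4-dimethoxyphenyl)-1,3,7-trimethoxy-8,9-dihydro-5H-benzo[7]annulen-5-one | COC1=CC(=O)c2cc(OC)cc(OC)c2[C@@H](c2ccc(OC)cc2OC)C1
F5 | step 9 | (9R)-7-(bromoacetyl)-9-(2,4-dimethoxyphenyl)-1,3-dimethoxy-8,9-dihydro-5H-benzo[7]annulen-5-one | BrCC(=O)C1=CC(=O)c2cc(OC)cc(OC)c2[C@@H](c2ccc(OC)cc2OC)C1
F6 | step 10 | lithium acetylide | [Li]C#C
F7 | step 20 | ortho-hydroxy diaryl carbinol from 31 (furan 1 cis; both carbinol epimers) | COc1ccc([C@H]2Oc3cc(O)c(C(O)c5cc(OC)cc(OC)c5)c4c3[C@H]2c2cc(OC)cc(OC)c2[C@@H](c2ccc(OC)cc2OC)C4)cc1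
F8 | step 20 | nonamethyl ether with furan 1 cis (2S,3R) and furan 2 trans (2′S,3′S) | COc1ccc([C@H]2Oc3cc4c(c5c3[C@H]2c2cc(OC)cc(OC)c2[C@@H](c2ccc(OC)cc2OC)C5)[C@H](c2cc(OC)cc(OC)c2)[C@@H](c2ccc(OC)cc2OC)O4)cc1
A1 | alternative 1 | 5-benzyloxy-3-diazo-2-(2,4-dimethoxyphenyl)-7-methoxychroman-4-one | [N-]=[N+]=C1C(=O)c2c(OCc3ccccc3)cc(OC)cc2O[C@@H]1c1ccc(OC)cc1OC
A2 | alternative 1 | methyl trans-4-benzyloxy-6-methoxy-2-(2,4-dimethoxyphenyl)-2,3-dihydrobenzofuran-3-carboxylate | COC(=O)[C@H]1c2c(OCc3ccccc3)cc(OC)cc2O[C@@H]1c1ccc(OC)cc1OC
A3 | alternative 2 | ortho-hydroxy diaryl carbinol on the trans-furan 1 tetracycle | COc1ccc([C@@H]2Oc3cc(O)c(C(O)c5cc(OC)cc(OC)c5)c4c3[C@H]2c2cc(OC)cc(OC)c2[C@@H](c2ccc(OC)cc2OC)C4)cc1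
A4 | alternative 2 | (2,4-dimethoxybenzyl)dimethylsulfonium tetrafluoroborate | COc1ccc(C[S+](C)C)c(OC)c1.F[B-](F)(F)F
A5 | alternative 2 | nonamethyl ether of the target (identical with 40) | COc1ccc([C@@H]2Oc3cc4c(c5c3[C@H]2c2cc(OC)cc(OC)c2[C@@H](c2ccc(OC)cc2OC)C5)[C@H](c2cc(OC)cc(OC)c2)[C@@H](c2ccc(OC)cc2OC)O4)cc1
A6 | alternative 3 | 4-[(2R)-2-(2-bromo-4,6-dimethoxyphenyl)-2-(2,4-dimethoxyphenyl)ethyl]-6-isopropoxy-2-(4-methoxyphenyl)benzofuran | COc1ccc(-c2cc3c(C[C@H](c4ccc(OC)cc4OC)c4c(Br)cc(OC)cc4OC)cc(OC(C)C)cc3o2)cc1
A7 | alternative 3 | benzofuran-fused dibenzocycloheptane | COc1ccc(-c2oc3cc(OC(C)C)cc4c3c2-c2cc(OC)cc(OC)c2[C@@H](c2ccc(OC)cc2OC)C4)cc1
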